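**Strategy.** The route rests on disconnecting both carbon–carbon bonds around the oxygen-bearing carbon of ring B: C3–C1′ to the side chain and, next to it, C4–C4a to aromatic ring A. One palladium-catalysed, enantioselective conjunctive coupling forms both bonds and sets C3 (3R) as a boronic ester, whose C–B bond later becomes C3–O2. It exploits the O–C3 carbinol flanked by the benzylic C4 methylene of ring A and the C1′–C5′ chain. The precursor is a four-coordinate vinylborate, made in the flask from vinylboronic pinacol ester and an (S)-4-silyloxypentyllithium, partnered with 2,5-dimethoxyphenyl triflate. C1 is added afterwards by oxa-Pictet–Spengler closure and oxidation.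

Key step: step 5

Remarks: isochroman numbering is used (C1, O2, C3, C4, C4a, C5–C8, C8a; ring A = benzene ring, ring B = oxygen heterocycle; side chain C1′–C5′). TBDPS = tert-butyldiphenylsilyl.

Assumption: the (Rp,Rp) antipode of the ferrocenyl ligand is taken to induce the 3R configuration; if the first run shows the opposite sense, the mirror-image ligand is used and nothing else changes.

**Step 1**
Reactants: 1 2,5-dimethoxyphenol
Product: 2 2,5-dimethoxyphenyl trifluoromethanesulfonate
Conditions: Tf2O, pyridine, CH2Cl2, 0 °C
Reagents that add atoms: trifluoromethanesulfonic anhydride, O=S(=O)(OS(=O)(=O)C(F)(F)F)C(F)(F)F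
Why: O-Sulfonylation of the phenol by Tf2O with pyridine as base is the standard aryl triflate synthesis and leaves the methyl ethers untouched.

**Step 2**
Reactants: 3 (S)-pent-4-en-2-ol
Product: 4 (S)-tert-butyl(pent-4-en-2-yloxy)diphenylsilane
Conditions: TBDPSCl, imidazole, DMF, rt
Reagents that add atoms: tert-butyl(chloro)diphenylsilane, CC(C)(C)[Si](Cl)(c1ccccc1)c1ccccc1
Why: Imidazole-promoted silylation of the secondary alcohol (silyl ether formation) does not touch the carbinol C–O bond, so the S configuration (future C4′) is kept; the bulky TBDPS group is chosen because it tolerates t-BuLi, resists O-to-C silyl migration in the derived alkyllithium and survives BF3·OEt2 in step 7 better than smaller silyl groups.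

**Step 3**
Reactants: 4 (S)-tert-butyl(pent-4-en-2-yloxy)diphenylsilane
Product: 6 (S)-4-(tert-butyldiphenylsilyloxy)pentan-1-ol, via alkyl-9-borabicyclononane 5 (not isolated)
Conditions: 9-BBN, THF, 0 °C → rt; then NaOH, H2O2, 0 °C → rt
Reagents that add atoms: hydrogen peroxide, OO
Why: Brown hydroboration–oxidation: 9-BBN adds to the terminal alkene with anti-Markovnikov regioselectivity and alkaline peroxide replaces boron by hydroxyl, giving the primary alcohol without touching the silyl ether or the stereocentre.

**Step 4**
Reactants: 6 (S)-4-(tert-butyldiphenylsilyloxy)pentan-1-ol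
Product: 7 (S)-tert-butyl[(5-iodopentan-2-yl)oxy]diphenylsilane
Conditions: I2, PPh3, imidazole, CH2Cl2, 0 °C → rt
Reagents that add atoms: iodine, II
Why: Appel-type iodination: the alkoxyphosphonium ion formed from PPh3/I2 is displaced by iodide in an SN2 reaction at the unhindered primary carbon, far from the stereocentre.

**Step 5**
Reactants: 7 (S)-tert-butyl[(5-iodopentan-2-yl)oxy]diphenylsilane; 8 vinylboronic acid pinacol ester; 2 2,5-dimethoxyphenyl trifluoromethanesulfonate
Product: 11 tert-butyl{[(2S,6R)-7-(2,5-dimethoxyphenyl)-6-(4,4,5,5-tetramethyl-1,3,2-dioxaborolan-2-yl)heptan-2-yl]oxy}diphenylsilane, via alkyllithium 9 (not isolated), via vinylboron ate complex 10 (not isolated)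
Conditions: t-BuLi (2.0 equiv), Et2O/pentane, −78 °C; 8, −78 °C → rt; evaporate; then 2, Pd(OAc)2 (2 mol%), (Rp,Rp)-1,1'-bis[bis(3,5-dimethylphenyl)phosphino]-2,2'-bis[(S)-α-(dimethylamino)benzyl]ferrocene (2.4 mol%), KOSO2CF3 (2 equiv), THF, 60 °C
Reagents that add atoms: none
Why: Two equivalents of t-BuLi convert iodide 7 into alkyllithium 9 by lithium–iodine exchange (the second equivalent consumes the t-BuI formed), and 9 adds to the vacant boron orbital of 8 to give the four-coordinate borate 10. Zerovalent palladium generated from Pd(OAc)2 and the bisphosphine inserts into the C–O bond of triflate 2; since triflate does not bind, the arylpalladium cation (divalent palladium) keeps a free site where the alkene of 10 coordinates, which triggers an anti 1,2-metallate shift of the C1′ alkyl group from boron to the neighbouring carbon (future C3) while the terminal carbon (future C4) becomes bonded to palladium, and C–C reductive elimination then forms C4–C4a. This is the enantioselective conjunctive cross-coupling of vinylboron ate complexes with aryl triflates, a known reaction for primary alkyl migrating groups and electron-rich triflates; no ring is closed. The new C3 stereocentre (3R) is fixed in the migration step by the C2-symmetric ferrocenyl bisphosphine, which exposes one face of the bound alkene; the existing 4′S centre lies several bonds away, so substrate bias should be negligible. Chemoselectivity for the metallate shift over direct transmetalation (plain Suzuki coupling of the vinyl or alkyl group) and over β-hydride elimination is needed and is secured by the chelating wide-bite-angle ligand on a cationic palladium centre; iodide left from the exchange would occupy that site, so KOSO2CF3 is added to remove it as insoluble KI. The triflate carries one ortho substituent only (OMe), leaving palladium accessible, and the silyl ether, pinacol ester and methyl ethers are inert under these neutral conditions.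

**Step 6**
Reactants: 11 tert-butyl{[(2S,6R)-7-(2,5-dimethoxyphenyl)-6-(4,4,5,5-tetramethyl-1,3,2-dioxaborolan-2-yl)heptan-2-yl]oxy}diphenylsilane
Product: 12 (2R,6S)-6-(tert-butyldiphenylsilyloxy)-1-(2,5-dimethoxyphenyl)heptan-2-ol
Conditions: H2O2, NaOH, THF/H2O, 0 °C → rt
Reagents that add atoms: hydrogen peroxide, OO
Why: Oxidation of the secondary boronic ester with alkaline hydrogen peroxide proceeds through a hydroperoxide ate complex and 1,2-shift of carbon from boron to oxygen with retention, so 3R is carried over unchanged; the TBDPS ether tolerates the brief cold basic conditions.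

**Step 7**
Reactants: 12 (2R,6S)-6-(tert-butyldiphenylsilyloxy)-1-(2,5-dimethoxyphenyl)heptan-2-ol
Product: 14 (3R)-3-[(4S)-4-(tert-butyldiphenylsilyloxy)pentyl]-5,8-dimethoxyisochroman, via methoxymethyl ether 13 (not isolated)
Conditions: CH2(OMe)2, BF3·OEt2, CH2Cl2, 0 °C → rt
Reagents that add atoms: dimethoxymethane, COCOC
Why: Oxa-Pictet–Spengler cyclisation: acetal exchange gives the methoxymethyl ether 13, BF3 ionises it to an oxocarbenium ion, and ring A attacks through its only free position ortho to the tether (activated by the adjacent methoxy group) to close ring B as a six-membered ring, a closure well established for 2,5-dimethoxyphenyl carbinols; C3 is not involved and the bulky secondary TBDPS ether should survive the Lewis acid at 0 °C.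

**Step 8**
Reactants: 14 (3R)-3-[(4S)-4-(tert-butyldiphenylsilyloxy)pentyl]-5,8-dimethoxyisochroman
Product: 15 (3R)-3-[(4S)-4-(tert-butyldiphenylsilyloxy)pentyl]-5,8-dimethoxyisochroman-1-one
Conditions: pyridinium chlorochromate C5H5NH[CrO3Cl], Celite, CH2Cl2, reflux
Reagents that add atoms: pyridinium chlorochromate, [O-][Cr](=O)(=O)Cl.c1cc[nH+]cc1
Why: Benzylic C–H oxidation of a cyclic benzyl ether by hexavalent chromium (isochroman to isochroman-1-one) should occur at C1, the only methylene activated by both ring A and O2, while the merely benzylic C4 and the silyl ether are left alone.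

**Step 9**
Reactants: 15 (3R)-3-[(4S)-4-(tert-butyldiphenylsilyloxy)pentyl]-5,8-dimethoxyisochroman-1-one
Product: 16 (3R)-3-[(4S)-4-hydroxypentyl]-5,8-dimethoxyisochroman-1-one
Conditions: Bu4NF, AcOH, THF, rt
Reagents that add atoms: none
Why: Fluoride-induced desilylation driven by the strong Si–F bond frees the 4′-hydroxyl; AcOH buffering keeps the medium non-basic so the lactone is not opened, and neither stereocentre is touched.

**Step 10**
Reactants: 16 (3R)-3-[(4S)-4-hydroxypentyl]-5,8-dimethoxyisochroman-1-one; 17 succinic anhydride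
Product: 18 4-{[(2S)-5-[(3R)-5,8-dimethoxy-1-oxoisochroman-3-yl]pentan-2-yl]oxy}-4-oxobutanoic acid
Conditions: DMAP (cat.), pyridine, rt
Reagents that add atoms: none
Why: DMAP-catalysed acylation (nucleophilic ring-opening of the cyclic anhydride) gives the hemisuccinate with its acid already free; the carbinol C–O bond is not broken, so 4′S is kept, and the phenols are still methyl ethers, so only one hydroxyl group can react.

**Step 11**
Reactants: 18 4-{[(2S)-5-[(3R)-5,8-dimethoxy-1-oxoisochroman-3-yl]pentan-2-yl]oxy}-4-oxobutanoic acid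
Product: 20 aspergimarin B, via quinone 19 (not isolated)
Conditions: (NH4)2Ce(NO3)6, MeCN/H2O, 0 °C; then Na2S2O4, H2O/EtOAc, rt
Reagents that add atoms: water, O
Why: Oxidative demethylation of the para-dimethoxyarene by tetravalent cerium (two one-electron oxidations, water adds at the ipso carbons and methanol leaves, so the new oxygens come from water) gives quinone 19, which Na2S2O4 reduces in the same work-up to the hydroquinone; esters, lactone, acid and both stereocentres are unaffected.

**Compound list**

1 | 2,5-dimethoxyphenol | COc1ccc(OC)c(O)c1 | starting material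
2 | 2,5-dimethoxyphenyl trifluoromethanesulfonate | COc1ccc(OC)c(OS(=O)(=O)C(F)(F)F)c1 | intermediate
3 | (S)-pent-4-en-2-ol | C=CC[C@H](C)O | starting material
4 | (S)-tert-butyl(pent-4-en-2-yloxy)diphenylsilane | C=CC[C@H](C)O[Si](c1ccccc1)(c1ccccc1)C(C)(C)C | intermediate
5 | 9-[(S)-4-(tert-butyldiphenylsilyloxy)pentyl]-9-borabicyclo[3.3.1]nonane (not isolated) | C[C@@H](CCCB1C2CCCC1CCC2)O[Si](c1ccccc1)(c1ccccc1)C(C)(C)C | intermediate
6 | (S)-4-(tert-butyldiphenylsilyloxy)pentan-1-ol | C[C@@H](CCCO)O[Si](c1ccccc1)(c1ccccc1)C(C)(C)C | intermediate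
7 | (S)-tert-butyl[(5-iodopentan-2-yl)oxy]diphenylsilane | C[C@@H](CCCI)O[Si](c1ccccc1)(c1ccccc1)C(C)(C)C | intermediate
8 | vinylboronic acid pinacol ester | C=CB1OC(C)(C)C(C)(C)O1 | starting material
9 | (S)-4-(tert-butyldiphenylsilyloxy)pentyllithium (not isolated) | [Li]CCC[C@H](C)O[Si](c1ccccc1)(c1ccccc1)C(C)(C)C | intermediate
10 | lithium [(S)-4-(tert-butyldiphenylsilyloxy)pentyl](ethenyl)(pinacolato)borate (not isolated) | C=C[B-]1(CCC[C@H](C)O[Si](c2ccccc2)(c2ccccc2)C(C)(C)C)OC(C)(C)C(C)(C)O1.[Li+] | intermediate
11 | tert-butyl{[(2S,6R)-7-(2,5-dimethoxyphenyl)-6-(4,4,5,5-tetramethyl-1,3,2-dioxaborolan-2-yl)heptan-2-yl]oxy}diphenylsilane | C[C@H](O[Si](c1ccccc1)(c1ccccc1)C(C)(C)C)CCC[C@@H](B1OC(C)(C)C(C)(C)O1)Cc1cc(OC)ccc1OC | intermediate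
12 | (2R,6S)-6-(tert-butyldiphenylsilyloxy)-1-(2,5-dimethoxyphenyl)heptan-2-ol | C[C@H](O[Si](c1ccccc1)(c1ccccc1)C(C)(C)C)CCC[C@@H](O)Cc1cc(OC)ccc1OC | intermediate
13 | tert-butyl{[(2S,6R)-7-(2,5-dimethoxyphenyl)-6-(methoxymethoxy)heptan-2-yl]oxy}diphenylsilane (not isolated) | C[C@H](O[Si](c1ccccc1)(c1ccccc1)C(C)(C)C)CCC[C@@H](OCOC)Cc1cc(OC)ccc1OC | intermediate
14 | (3R)-3-[(4S)-4-(tert-butyldiphenylsilyloxy)pentyl]-5,8-dimethoxyisochroman | C[C@H](O[Si](c1ccccc1)(c1ccccc1)C(C)(C)C)CCC[C@@H]1Cc2c(OC)ccc(OC)c2CO1 | intermediate
15 | (3R)-3-[(4S)-4-(tert-butyldiphenylsilyloxy)pentyl]-5,8-dimethoxyisochroman-1-one | C[C@H](O[Si](c1ccccc1)(c1ccccc1)C(C)(C)C)CCC[C@@H]1Cc2c(OC)ccc(OC)c2C(=O)O1 | intermediate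
16 | (3R)-3-[(4S)-4-hydroxypentyl]-5,8-dimethoxyisochroman-1-one | C[C@H](O)CCC[C@@H]1Cc2c(OC)ccc(OC)c2C(=O)O1 | intermediate
17 | succinic anhydride | O=C1CCC(=O)O1 | starting material
18 | 4-{[(2S)-5-[(3R)-5,8-dimethoxy-1-oxoisochroman-3-yl]pentan-2-yl]oxy}-4-oxobutanoic acid | C[C@@H](CCC[C@@H]1Cc2c(OC)ccc(OC)c2C(=O)O1)OC(=O)CCC(=O)O | intermediate
19 | 4-{[(2S)-5-[(3R)-1,5,8-trioxo-3,4,5,8-tetrahydro-1H-isochromen-3-yl]pentan-2-yl]oxy}-4-oxobutanoic acid (quinone, not isolated) | C[C@@H](CCC[C@@H]1CC2=C(C(=O)C=CC2=O)C(=O)O1)OC(=O)CCC(=O)O | intermediate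
20 | aspergimarin B, 4-{[(2S)-5-[(3R)-5,8-dihydroxy-1-oxoisochroman-3-yl]pentan-2-yl]oxy}-4-oxobutanoic acid | C[C@@H](CCC[C@@H]1Cc2c(O)ccc(O)c2C(=O)O1)OC(=O)CCC(=O)O | target

**Count.** Total step count: 11 steps. Longest linear sequence: 10 steps (steps 2–11, from (S)-pent-4-en-2-ol).

**Steps most likely to fail**

1. Step 5. The catalyst may be poisoned by iodide that is not fully precipitated, direct transmetalation may outrun the metallate shift, the ortho-methoxy group may slow the coupling, or facial selectivity at C3 may be insufficient. The fallback replaces the catalytic shift by a reagent-controlled lithiation–borylation; it sets out from alkene 4 and comes back to the route at boronate 11. Alkene 4 is hydroborated with pinacolborane under [Ir(cod)Cl]2/dppe catalysis to the primary (S)-alkylboronic pinacol ester F1. Commercial 2-(2,5-dimethoxyphenyl)ethanol (COc1ccc(OC)c(CCO)c1) is acylated with N,N-diisopropylcarbamoyl chloride and Et3N to the 2-(2,5-dimethoxyphenyl)ethyl N,N-diisopropylcarbamate F2. Deprotonation of F2 with s-BuLi and (+)-sparteine in Et2O at −78 °C (the antipode expected to give the R-configured organolithium) should give the configurationally stable α-lithiated carbamate F3, which is not isolated. F1 adds to it with retention to give the boronate complex F4, also not isolated. On warming with MgBr2·OEt2 the C1′ alkyl group migrates from boron to carbon with inversion and expels the carbamate, giving 11. In this variant C4–C4a is already present, and C3–C1′ and the C3 configuration are set by the chiral diamine.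

2. Step 8. Conversion at C1 may be slow, and forcing it may bring over-oxidation at the benzylic C4 or degradation of the electron-rich ring. The fallback splits the oxidation into two mild stages; it sets out from isochroman 14 and comes back at lactone 15. DDQ in CH2Cl2 with aqueous pH 7 buffer abstracts hydride selectively from C1 (the only position giving an oxygen-stabilised cation conjugated to ring A), and water capture gives the 1-hydroxyisochroman (lactol) F5 as a mixture of C1 epimers. Dess–Martin periodinane in CH2Cl2 then oxidises the lactol to 15.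

3. Step 11. Electron transfer from the ester-deactivated ring to tetravalent cerium may be sluggish, and the acyl quinone may add water or be over-oxidised before it is reduced. The fallback first raises the electron density of the ring; it sets out from 18 and comes back at quinone 19 and hence at target 20. BCl3 in CH2Cl2 (−78 → 0 °C) should cleave only the C8 methyl ether, through chelation to the lactone carbonyl, giving the 8-hydroxy-5-methoxy hemisuccinate F6. This para-methoxyphenol is then oxidised under much milder conditions by PhI(OAc)2 in MeCN/H2O to quinone 19, and Na2S2O4 reduces 19 to 20 as in the main route.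

**Further compounds**

F1 | step 5 | (S)-tert-butyldiphenyl{[5-(4,4,5,5-tetramethyl-1,3,2-dioxaborolan-2-yl)pentan-2-yl]oxy}silane | C[C@@H](CCCB1OC(C)(C)C(C)(C)O1)O[Si](c1ccccc1)(c1ccccc1)C(C)(C)C
F2 | step 5 | 2-(2,5-dimethoxyphenyl)ethyl N,N-diisopropylcarbamate | COc1ccc(OC)c(CCOC(=O)N(C(C)C)C(C)C)c1
F3 | step 5 | (R)-2-(2,5-dimethoxyphenyl)-1-lithioethyl N,N-diisopropylcarbamate (not isolated) | [Li][C@H](Cc1cc(OC)ccc1OC)OC(=O)N(C(C)C)C(C)C
F4 | step 5 | lithium boronate complex of F1 and F3 (not isolated) | C[C@@H](CCC[B-]1([C@H](Cc2cc(OC)ccc2OC)OC(=O)N(C(C)C)C(C)C)OC(C)(C)C(C)(C)O1)O[Si](c1ccccc1)(c1ccccc1)C(C)(C)C.[Li+]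
F5 | step 8 | (3R)-3-[(4S)-4-(tert-butyldiphenylsilyloxy)pentyl]-5,8-dimethoxyisochroman-1-ol (C1 epimers) | C[C@H](O[Si](c1ccccc1)(c1ccccc1)C(C)(C)C)CCC[C@@H]1Cc2c(OC)ccc(OC)c2C(O)O1
F6 | step 11 | 4-{[(2S)-5-[(3R)-8-hydroxy-5-methoxy-1-oxoisochroman-3-yl]pentan-2-yl]oxy}-4-oxobutanoic acid | C[C@@H](CCC[C@@H]1Cc2c(OC)ccc(O)c2C(=O)O1)OC(=O)CCC(=O)O
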